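(The numbers in the tables were computed for an exercise.)

Which way of putting in the same charges leaves the most target at the end?

| flask | starting material | partner | remark | time |
|---|---|---|---|---|
| Sunday's | 20 mM | 40 mM | run made earlier |  |
| Friday's | 13 mM | 40 mM | run made earlier |  |
| Thursday's | 30 mM | 40 mM | run made earlier |  |
| summer | 20 mM (fed, over 4.0 min) | 40.0 mM | all else is in the flask from the start; the feed brings no volume worth counting | 25 min |
| dawn | 20 mM (fed, over 15 min) | 40.0 mM | all else is in the flask from the start; the feed brings no volume worth counting | 25 min |
| dusk | 20 mM | 40.0 mM (fed, over 15 min) | all else is in the flask from the start; the feed brings no volume worth counting | 25 min |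
| autumn | 20 mM | 40.0 mM | everything together at the start | 25 min |
| midnight | 20 mM | 40.0 mM (in portions, 4, over 15 min) | first portion at the start, last at 15 min | 25 min |

- Sunday's (time / min: target / %, starting material / %): 6.00: 14.8, 85.8; 12.0: 24.8, 70.7; 20.0: 33.9, 56.9; 25.0: 37.0, 51.4
- Friday's (time / min: target / %, starting material / %): 8.00: 18.5, 76.8; 15.0: 28.9, 64.7; 25.0: 38.9, 48.8; 30.0: 43.9, 43.4
- Thursday's (time / min: target / %, starting material / %): 4.00: 9.5, 89.1; 10.0: 19.8, 74.9; 20.0: 31.8, 58.4; 30.0: 38.4, 47.4

(each reading ± 1 percentage point)

- which flask leads in amount of target, in percent of the starting material charged ("all alike" within 1.5 percentage points) (summer / dawn / dusk / autumn / midnight / all alike)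
- how much target is there at the end, in percent of the starting material charged: summer
- how much target is there at the end, in percent of the starting material charged: dawn
- how much target is there at the end, in percent of the starting material charged: dusk
- how much target is there at the end, in percent of the starting material charged: autumn
- how much target is there at the end, in percent of the starting material charged: midnight



I start from the readings. Sunday's run keeps 51.4 % of its starting material at 25.0 min, and Friday's, with less charged, keeps 48.8 % at the same time. So the percent left follows the charge weakly, and each molecule of starting material runs on its own clock, which is pseudo-first-order behaviour. Sunday's run gives a mean rate constant κ and its time constant τ: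

κ = ln(charged/left)/time = 0.0266 min⁻¹

τ = 1/κ = 37.6 min

Replacing the curve by this mean puts 72.7 % left at 12.0 min, where Sunday's reading is 70.7 %.

Now the ladder, fastest first. The quick feed takes 4.0 min, or 0.106 of τ, so summer's starting material is in early. The slow addition takes 15 min, shorter than τ, so dawn, dusk and midnight react during their additions, but mean values should still serve. The run, 25 min, is also shorter than τ, so time lost is target lost.

Fed steadily, starting material waits on average half the feed time. Partner fed steadily or in equal portions stands on average near half its charge during the addition. The earlier runs hold 40 mM partner each and cannot show that the rate follows partner, so I assume it. A flask with an addition then loses half the addition time, so I define the working clock θ, the run time minus that loss, which for the slow additions is 17.5 min. I read Sunday's target at θ, straight between readings: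

dawn, dusk, midnight: θ = 17.5 min, target 31.1 %, starting material left 62.8 %

summer: θ = 23.0 min, target 35.8 %

autumn: θ = 25 min, target 37.0 %

The forecast, reasoning that “Percent SM left barely depends on SM charge”, names autumn with 37.4 %, then summer 35.8 %, dawn 30 %, dusk 29.3 % and midnight 29.4 %, which puts the slow flasks below my figure.

The flasks give autumn in the lead with 37.4 %, then summer 35.8 %, dusk 30.5 %, midnight 30.4 % and dawn 30.3 %.

    starting material ⇌ reactive form (K = 0.00740, k = 1.40 min⁻¹)
    partner + reactive form → target (k = 110 M⁻¹ min⁻¹)
    target ⇌ isomer of the product (K = 0.410, k = 0.0500 min⁻¹)

Dawn holds 61 % starting material at the end, 1.8 percentage points under the reckoned 62.8 %. Autumn's lead over dawn, 7.1 points, rests in part on two back steps acting together, reactive form to starting material and isomer of the product to target: without the first the lead is −1.8 points, without the second 1.5 points. On the same clock of 17.5 min, with κ scaled to the partner charged, a flask like dawn but with 16 mM partner should keep 83.0 % starting material at the end, and it holds 81.6 %.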